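(The numbers in the tables were computed on assumed constants; noise was put on by code.)

Slowness shows as creeping, and the earlier runs do not creep: in the south-east run product reads 58.2% at 4.00 min and 59.9% at 12.0 min, and in the south run 83.2% at 3.00 min and 83.5% at 12.0 min.

| setting | south-east | south | flask |
|---|---|---|---|
| substrate | 20 mM (in portions, 4) | 20 mM (in portions, 4) | 20 mM (in portions, 4) |
| partner | 0.70 equiv | 1.1 equiv | 0.500 equiv |
| precatalyst | 0.1 mol% | 0.1 mol% | 0.1 mol% |
| remark | run made earlier; portions every 2.5 s | run made earlier; portions every 2.5 s | the portions of substrate follow each other after 2.5 s, the first at the start |
| time |  |  | 12 min |

| run | time / min | substrate / % | product / % |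
|---|---|---|---|
| south-east | 1.50 | 47.3 | 49.5 |
| south-east | 4.00 | 39.7 | 58.2 |
| south-east | 8.00 | 39.8 | 61.0 |
| south-east | 12.0 | 40.3 | 59.9 |
| south | 3.00 | 19.8 | 83.2 |
| south | 6.00 | 19.1 | 81.6 |
| south | 10.0 | 16.3 | 81.4 |
| south | 12.0 | 19.6 | 83.5 |

(each reading ± 1 percentage point)

- the state of affairs at 12 min: stopped, and by what, or still going (all of the substrate has reacted / no working catalyst is left / it is still moving / the partner has run out first / forward and back rates have come level)
- part of the substrate gone at 12 min
- the product standing at 12 min, as a percentage of the substrate charged

- the numbers in the tables scatter by 1 percentage point (one standard deviation)
- the reaction counts as stopped when no species that holds the substrate changes by six tenths of a point or more over the second half of the time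

The bench rule says that product stops at what the limiting reagent allows. In the south-east run the partner is that reagent, and product stands at a ratio of 0.856 to its charge. In the south run the substrate is that reagent, and product stands at 83.5%. Both runs stop short of the rule, with substrate and product still summing to about the whole charge.

So the reckoning here freezes a different quantity. Let P and S be product and substrate as fractions of the substrate charged, and let B be the partner left in equivalents, its charge minus P. The quotient P/(S·B) reads 14.7 in the south-east run and 16.1 in the south run. Their mean 15.4 is Q, the equilibrium constant in units of the charge.

Applied to this flask, with 0.500 equiv of partner, the rule would make P and S equal. Q then requires B = 0.0649 equiv, a ratio of 0.130 to the charge, and that ratio is the rule's border: it must be small for the rule to hold, and here it is well above the scatter. Solving the quotient for this flask, my own reckoning gives product 44.7%.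

The forecast says forward and back rates have come level, with conversion 44.7% and product 44.6%, on the ground that “the limit is equilibrium, not partner exhaustion”.

The flask gives forward and back rates have come level, with conversion 44.9% and product 44.9%.

    partner + precatalyst → catalyst + spent reagent (k = 2.18 /M/s)
    substrate + partner + catalyst ⇌ product + catalyst, rate k2*[substrate]*[partner]*[catalyst] forward; the back reaction follows from the equilibrium constant (K = 820 /M, k = 1.17 × 10⁵ /M²/s)

The falling level of partner is the main reason that this flask stands where it does: with the partner held level, the run reaches conversion 89.1% against 44.9%. The forecast's stop would turn wrong if the back step were taken away: that run reaches conversion 49.9%, and the back step is a part of the reason for the stop. In a neighbour flask with 0.200 equiv of partner, Q gives product 18.5%, and the computed result is 18.5%.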